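**Retrosynthetic overview**

1. The enabling feature (cembrane numbering) is the tertiary allylic carbinol C8 (CH3, OH) bonded to the E-C6=C7 olefin inside the 14-membered carbocycle and insulated from C3=C4 by the C5 methylene. It is the retron of an alkenylmetal addition to a methyl ketone, so C6=C7 can be carried as a terminal alkyne.
2. C7–C8 is disconnected last: one-pot hydroboration, boron-to-zinc exchange and titanium-catalysed asymmetric alkenyl transfer closes the macrocycle from seco alkynyl ketone 21, setting 6E and 8R.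
3. The cis-fused methylene lactone (C1–C2 bond and C16–O bond) comes from a chromium-catalysed asymmetric syn 2-(alkoxycarbonyl)allylation of enynal 18 with allylic bromide 11.
4. Bromide 11 comes from 6-methylhept-5-en-2-one by allylic oxidation, Brown allylation (C13), matched Sharpless epoxidation (C11, C12), ozonolysis and a Morita–Baylis–Hillman reaction; enynal 18 comes from prenyl acetate.
5. Ring order: oxirane (step 4), γ-lactone (step 14), 14-membered carbocycle (step 15); the end-game exchanges the C13 silyl ether for the acetate.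

Key step: step 15

Remark: cembrane numbering is used throughout (C1 carries C15 of the methylene lactone, C2 the lactone oxygen, C4/C8/C12 the methyl groups); in this numbering the target SMILES is read as 1S,2S,3E,6E,8R,11S,12R,13S with a cis-fused lactone and an erythro C12/C13 epoxy-carbinol relationship.

Step 1
Reactants: 1 6-methylhept-5-en-2-one
Product: 2 (5E)-7-hydroxy-6-methylhept-5-en-2-one
Conditions: SeO2 (0.3 equiv), tBuOOH (2.5 equiv), salicylic acid (0.1 equiv), CH2Cl2, 23 °C
Reagents that add atoms: tert-butyl hydroperoxide, CC(C)(C)OO (oxygen relayed by catalytic SeO2, O=[Se]=O)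
Why: Riley allylic oxidation (ene reaction, then [2,3]-shift) attacks the methyl group trans to the chain, so the E-allylic alcohol should form while the ketone is left alone at room temperature; any over-oxidised enal 3 converges in step 2.

Step 2
Reactants: 2 (5E)-7-hydroxy-6-methylhept-5-en-2-one
Product: 3 (2E)-2-methyl-6-oxohept-2-enal
Conditions: MnO2 (15 equiv), CH2Cl2, 23 °C
Reagents that add atoms: none
Why: MnO2 oxidises only the allylic alcohol and leaves the olefin geometry and the saturated ketone untouched.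

Step 3
Reactants: 3 (2E)-2-methyl-6-oxohept-2-enal
Product: 4 (5E,7S)-7-hydroxy-6-methyldeca-5,9-dien-2-one
Conditions: (−)-B-allyldiisopinocampheylborane (1.05 equiv, preformed solution in pentane), Et2O, −78 °C; then 3 M NaOH, 30% H2O2, 0 to 23 °C
Reagents that add atoms: (−)-B-allyldiisopinocampheylborane, C=CCB([C@@H]1C[C@@H]2C[C@H]([C@H]1C)C2(C)C)[C@@H]1C[C@@H]2C[C@H]([C@H]1C)C2(C)C
Why: Brown allylation through a closed chair transition state is fast for the aldehyde and slow for the methyl ketone at −78 °C, and the (+)-α-pinene-derived reagent should add to the Si face of the enal, setting C13 as S.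

Step 4
Reactants: 4 (5E,7S)-7-hydroxy-6-methyldeca-5,9-dien-2-one
Product: 5 4-{(2S,3S)-3-[(1S)-1-hydroxybut-3-en-1-yl]-3-methyloxiran-2-yl}butan-2-one
Conditions: Ti(OiPr)4 (0.1 equiv), L-(+)-diisopropyl tartrate (0.12 equiv), tBuOOH (2 equiv), 4 Å molecular sieves, CH2Cl2, −20 °C
Reagents that add atoms: tert-butyl hydroperoxide, CC(C)(C)OO
Why: Sharpless asymmetric epoxidation in its matched sense (the S carbinol is the fast-reacting partner of the L-(+)-tartrate) should give the erythro epoxy alcohol, setting C11 and C12 by reagent and substrate control together, while the remote vinyl group and the ketone do not react.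

Step 5
Reactants: 5 4-{(2S,3S)-3-[(1S)-1-hydroxybut-3-en-1-yl]-3-methyloxiran-2-yl}butan-2-one
Product: 6 4-{(2S,3R)-3-methyl-3-[(1S)-1-(triethylsilyloxy)but-3-en-1-yl]oxiran-2-yl}butan-2-one
Conditions: Et3SiCl (1.3 equiv), imidazole (2.5 equiv), DMAP (0.05 equiv), DMF, 0 to 23 °C
Reagents that add atoms: chlorotriethylsilane, CC[Si](Cl)(CC)CC
Why: standard silylation of the secondary alcohol; the triethylsilyl ether should survive steps 6 to 15 and can later be removed with buffered fluoride, without acid near the epoxide.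

Step 6
Reactants: 6 4-{(2S,3R)-3-methyl-3-[(1S)-1-(triethylsilyloxy)but-3-en-1-yl]oxiran-2-yl}butan-2-one
Product: 7 (3S)-3-[(2R,3S)-2-methyl-3-(3-oxobutyl)oxiran-2-yl]-3-(triethylsilyloxy)propanal
Conditions: O3, CH2Cl2, −78 °C; then PPh3 (1.2 equiv), −78 to 23 °C
Reagents that add atoms: ozone, [O-][O+]=O
Why: ozonolysis with reductive work-up cleaves the only C=C bond left, the terminal vinyl group, to the C1 aldehyde.

Step 7
Reactants: 7 (3S)-3-[(2R,3S)-2-methyl-3-(3-oxobutyl)oxiran-2-yl]-3-(triethylsilyloxy)propanal; 8 methyl acrylate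
Product: 9 methyl (5S)-3-hydroxy-2-methylidene-5-[(2R,3S)-2-methyl-3-(3-oxobutyl)oxiran-2-yl]-5-(triethylsilyloxy)pentanoate (both C3 epimers)
Conditions: 8 (10 equiv, neat), DABCO (0.5 equiv), 23 °C, several days
Reagents that add atoms: none
Why: Morita–Baylis–Hillman reaction: the amine-derived acrylate enolate attacks the unhindered aldehyde and not the ketone, and the new carbinol centre is formed as a mixture that is erased in step 8.

Step 8
Reactants: 9 methyl (5S)-3-hydroxy-2-methylidene-5-[(2R,3S)-2-methyl-3-(3-oxobutyl)oxiran-2-yl]-5-(triethylsilyloxy)pentanoate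
Product: 11 methyl (2Z,5S)-2-(bromomethyl)-5-[(2R,3S)-2-methyl-3-(3-oxobutyl)oxiran-2-yl]-5-(triethylsilyloxy)pent-2-enoate, via allylic mesylate 10 (not isolated)
Conditions: MsCl (1.2 equiv), Et3N (1.5 equiv), CH2Cl2, −20 °C; then LiBr (3 equiv), THF, 0 to 23 °C
Reagents that add atoms: lithium bromide, [Li+].[Br-]; methanesulfonyl chloride, CS(=O)(=O)Cl (atoms in intermediate 10 only)
Why: mesylation followed by SN2′ displacement with bromide moves the double bond into conjugation and should give the thermodynamically preferred Z bromide (chain cis to CH2Br) without strong acid, so the epoxide and silyl ether are not at risk.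

Step 9
Reactants: 12 3-methylbut-2-en-1-yl acetate
Product: 13 (2E)-4-hydroxy-3-methylbut-2-en-1-yl acetate
Conditions: SeO2 (0.3 equiv), tBuOOH (2.5 equiv), salicylic acid (0.1 equiv), CH2Cl2, 23 °C
Reagents that add atoms: tert-butyl hydroperoxide, CC(C)(C)OO (oxygen relayed by catalytic SeO2, O=[Se]=O)
Why: Riley allylic oxidation is selective for the methyl group trans to the CH2OAc substituent, which fixes the 3E geometry of the later C3=C4 olefin.

Step 10
Reactants: 13 (2E)-4-hydroxy-3-methylbut-2-en-1-yl acetate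
Product: 14 (2E)-4-bromo-3-methylbut-2-en-1-yl acetate
Conditions: CBr4 (1.2 equiv), PPh3 (1.25 equiv), CH2Cl2, 0 °C
Reagents that add atoms: carbon tetrabromide, BrC(Br)(Br)Br
Why: Appel bromination converts the primary allylic alcohol into the bromide by SN2 without touching the acetate or the olefin geometry.

Step 11
Reactants: 14 (2E)-4-bromo-3-methylbut-2-en-1-yl acetate; 15 ethynyl(trimethyl)silane
Product: 16 (2E)-3-methyl-6-(trimethylsilyl)hex-2-en-5-yn-1-yl acetate
Conditions: CuI (1.0 equiv), NaI (1.0 equiv), K2CO3 (1.5 equiv), DMF, 23 °C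
Reagents that add atoms: none
Why: copper-mediated coupling of a terminal alkyne with a primary allylic bromide proceeds at the α-carbon under nearly neutral conditions and should give the skipped 1,4-enyne with retention of the E olefin; the allylic acetate is not displaced.

Step 12
Reactants: 16 (2E)-3-methyl-6-(trimethylsilyl)hex-2-en-5-yn-1-yl acetate
Product: 17 (2E)-3-methylhex-2-en-5-yn-1-ol
Conditions: K2CO3 (0.5 equiv), MeOH, 0 to 23 °C
Reagents that add atoms: none
Why: methanolysis with carbonate removes the acetate and the C-silyl group in one operation, and this mild base should not isomerise the skipped enyne.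

Step 13
Reactants: 17 (2E)-3-methylhex-2-en-5-yn-1-ol
Product: 18 (2E)-3-methylhex-2-en-5-ynal
Conditions: MnO2 (15 equiv), CH2Cl2, 23 °C; filtered and used at once as a solution
Reagents that add atoms: none
Why: MnO2 oxidises the allylic alcohol under neutral conditions, which avoids deconjugation at the acidic C5 methylene of the enal.

Step 14
Reactants: 11 methyl (2Z,5S)-2-(bromomethyl)-5-[(2R,3S)-2-methyl-3-(3-oxobutyl)oxiran-2-yl]-5-(triethylsilyloxy)pent-2-enoate; 18 (2E)-3-methylhex-2-en-5-ynal
Product: 21 (4S,5S)-3-methylidene-5-[(1E)-2-methylpent-1-en-4-yn-1-yl]-4-{(2S)-2-[(2R,3S)-2-methyl-3-(3-oxobutyl)oxiran-2-yl]-2-(triethylsilyloxy)ethyl}oxolan-2-one, via O-trimethylsilyl hydroxy ester 19 (not isolated), via syn-hydroxy ester 20 (not isolated)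
Conditions: 18 (1.5 equiv), CrCl2 (0.1 equiv), tridentate carbazole bis(oxazoline) ligand (0.12 equiv), iPr2NEt (0.3 equiv), Mn powder (2 equiv), Me3SiCl (1.5 equiv), THF, 0 to 23 °C; then 10% aq. citric acid, THF, 0 °C; then PPTS (0.1 equiv), CH2Cl2, 23 °C
Reagents that add atoms: chlorotrimethylsilane, C[Si](C)(C)Cl (atoms in intermediate 19 only)
Why: catalytic asymmetric chromium-mediated (Nozaki–Hiyama-type) 2-(alkoxycarbonyl)allylation: the Z allylchromium reacts through a closed chair transition state with the aldehyde substituent equatorial, which gives the syn adduct and hence the cis-lactone, the ligand enantiomer that directs attack to the Re face of the aldehyde sets C1 and C2 as S,S, the aldehyde reacts far faster than the ketone, and mild acid then removes only the O–SiMe3 group and closes the lactone.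

Step 15
Reactants: 21 (4S,5S)-3-methylidene-5-[(1E)-2-methylpent-1-en-4-yn-1-yl]-4-{(2S)-2-[(2R,3S)-2-methyl-3-(3-oxobutyl)oxiran-2-yl]-2-(triethylsilyloxy)ethyl}oxolan-2-one
Product: 24 (1S,2S,3E,6E,8R,11S,12R,13S)-11,12-epoxy-8-hydroxy-13-(triethylsilyloxy)cembra-3,6,15(17)-trien-16,2-olide, via alkenyldicyclohexylborane 22 (not isolated), via alkenyl(methyl)zinc 23 (not isolated)
Conditions: Cy2BH (1.05 equiv, prepared beforehand), toluene, 0 °C, 1 h; Me2Zn (2.5 equiv), −78 to −20 °C; this solution added over 10 h by syringe pump to Ti(OiPr)4 (1.2 equiv) and the trans-cyclohexane-1,2-diamine-derived bis(2-exo-hydroxycamphor-10-sulfonamide) ligand (0.2 equiv) in toluene, 23 °C, final concentration 2 mM; then aq. NaHCO3 and potassium sodium tartrate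
Reagents that add atoms: dicyclohexylborane, B(C1CCCCC1)C1CCCCC1 (atoms in intermediate 22 only); dimethylzinc, C[Zn]C (atoms in intermediate 23 only)
Why: Proposed new method: syn-hydroboration of the terminal C6≡C7 alkyne gives the E alkenylborane, boron-to-zinc exchange gives an E alkenyl(methyl)zinc that does not attack the remote methyl ketone by itself, and the chiral titanium bis(sulfonamide) diolate then activates the C8 carbonyl and transfers the alkenyl group in a 1,2-addition that forms C7–C8. The closest known reaction types are the alkenylzinc macrocyclisation of ω-alkynals by hydroboration/boron–zinc exchange under chiral amino-alcohol catalysis and the intermolecular titanium-catalysed enantioselective addition of alkenylzinc reagents to methyl ketones; their combination on a ketone in a ring closure is new. The 14-membered carbocycle closes in a 14-exo-trig mode, helped by the rigid cis-lactone, the E-C3=C4 olefin and the trans-epoxide of the seco chain and by slow addition to the catalyst. C8, the only new stereocentre, is set by the catalyst: the ligand antipode is chosen for alkenyl delivery to the Si face of the ketone (O > C9 > C19), giving 8R, and the nearest resident stereocentre (C11) is three atoms away and should not override it. The 6E geometry follows from cis addition of B–H and is kept on transmetalation. The step needs hydroboration of the alkyne in preference to the ketone, the trisubstituted C3=C4 olefin and the electron-poor methylene lactone, which the bulk of Cy2BH and the single monosubstituted alkyne secure, and it needs alkenyl to transfer faster than methyl, which is the normal order for mixed alkenyl(alkyl)zincs.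

Step 16
Reactants: 24 (1S,2S,3E,6E,8R,11S,12R,13S)-11,12-epoxy-8-hydroxy-13-(triethylsilyloxy)cembra-3,6,15(17)-trien-16,2-olide
Product: 25 (1S,2S,3E,6E,8R,11S,12S,13S)-11,12-epoxy-8,13-dihydroxycembra-3,6,15(17)-trien-16,2-olide
Conditions: Bu4NF (1.5 equiv), AcOH (1.5 equiv), THF, 0 to 23 °C
Reagents that add atoms: none
Why: fluoride buffered with acetic acid cleaves the Si–O bond without acid or strong base, so the C8 hydroxyl/C11–C12 epoxide pair (prone to acid-catalysed 5-exo ether formation) and the methylene lactone should survive.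

Step 17
Reactants: 25 (1S,2S,3E,6E,8R,11S,12S,13S)-11,12-epoxy-8,13-dihydroxycembra-3,6,15(17)-trien-16,2-olide
Product: 26 (1S,2S,3E,6E,8R,11S,12R,13S)-13-acetoxy-11,12-epoxy-8-hydroxycembra-3,6,15(17)-trien-16,2-olide (CNP0288879.3)
Conditions: Ac2O (1.5 equiv), pyridine (3 equiv), DMAP (0.05 equiv), CH2Cl2, 0 °C
Reagents that add atoms: acetic anhydride, CC(=O)OC(C)=O
Why: DMAP-catalysed acetylation takes place at the secondary C13 hydroxyl, the tertiary allylic C8 hydroxyl being far less reactive under these conditions.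

**Compound list**

1 | 6-methylhept-5-en-2-one | CC(=O)CCC=C(C)C | starting material
2 | (5E)-7-hydroxy-6-methylhept-5-en-2-one | CC(=O)CC/C=C(\C)CO | intermediate
3 | (2E)-2-methyl-6-oxohept-2-enal | CC(=O)CC/C=C(\C)C=O | intermediate
4 | (5E,7S)-7-hydroxy-6-methyldeca-5,9-dien-2-one | CC(=O)CC/C=C(\C)[C@@H](O)CC=C | intermediate
5 | 4-{(2S,3S)-3-[(1S)-1-hydroxybut-3-en-1-yl]-3-methyloxiran-2-yl}butan-2-one | CC(=O)CC[C@@H]1O[C@@]1(C)[C@@H](O)CC=C | intermediate
6 | 4-{(2S,3R)-3-methyl-3-[(1S)-1-(triethylsilyloxy)but-3-en-1-yl]oxiran-2-yl}butan-2-one | CC(=O)CC[C@@H]1O[C@@]1(C)[C@@H](O[Si](CC)(CC)CC)CC=C | intermediate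
7 | (3S)-3-[(2R,3S)-2-methyl-3-(3-oxobutyl)oxiran-2-yl]-3-(triethylsilyloxy)propanal | CC(=O)CC[C@@H]1O[C@@]1(C)[C@@H](O[Si](CC)(CC)CC)CC=O | intermediate
8 | methyl acrylate | C=CC(=O)OC | starting material
9 | methyl (5S)-3-hydroxy-2-methylidene-5-[(2R,3S)-2-methyl-3-(3-oxobutyl)oxiran-2-yl]-5-(triethylsilyloxy)pentanoate (C3 epimers) | CC(=O)CC[C@@H]1O[C@@]1(C)[C@@H](O[Si](CC)(CC)CC)CC(O)C(=C)C(=O)OC | intermediate
10 | methyl (5S)-3-(methanesulfonyloxy)-2-methylidene-5-[(2R,3S)-2-methyl-3-(3-oxobutyl)oxiran-2-yl]-5-(triethylsilyloxy)pentanoate | CC(=O)CC[C@@H]1O[C@@]1(C)[C@@H](O[Si](CC)(CC)CC)CC(OS(C)(=O)=O)C(=C)C(=O)OC | intermediate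
11 | methyl (2Z,5S)-2-(bromomethyl)-5-[(2R,3S)-2-methyl-3-(3-oxobutyl)oxiran-2-yl]-5-(triethylsilyloxy)pent-2-enoate | CC(=O)CC[C@@H]1O[C@@]1(C)[C@@H](O[Si](CC)(CC)CC)C/C=C(\CBr)C(=O)OC | intermediate
12 | 3-methylbut-2-en-1-yl acetate (prenyl acetate) | CC(C)=CCOC(C)=O | starting material
13 | (2E)-4-hydroxy-3-methylbut-2-en-1-yl acetate | CC(=O)OC/C=C(\C)CO | intermediate
14 | (2E)-4-bromo-3-methylbut-2-en-1-yl acetate | CC(=O)OC/C=C(\C)CBr | intermediate
15 | ethynyl(trimethyl)silane | C#C[Si](C)(C)C | starting material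
16 | (2E)-3-methyl-6-(trimethylsilyl)hex-2-en-5-yn-1-yl acetate | CC(=O)OC/C=C(\C)CC#C[Si](C)(C)C | intermediate
17 | (2E)-3-methylhex-2-en-5-yn-1-ol | OC/C=C(\C)CC#C | intermediate
18 | (2E)-3-methylhex-2-en-5-ynal | O=C/C=C(\C)CC#C | intermediate
19 | methyl (3S,4S,5E)-6-methyl-2-methylidene-3-{(2S)-2-[(2R,3S)-2-methyl-3-(3-oxobutyl)oxiran-2-yl]-2-(triethylsilyloxy)ethyl}-4-(trimethylsilyloxy)non-5-en-8-ynoate | C=C(C(=O)OC)[C@@H]([C@@H](O[Si](C)(C)C)/C=C(\C)CC#C)C[C@H](O[Si](CC)(CC)CC)[C@]1(C)O[C@H]1CCC(C)=O | intermediate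
20 | methyl (3S,4S,5E)-4-hydroxy-6-methyl-2-methylidene-3-{(2S)-2-[(2R,3S)-2-methyl-3-(3-oxobutyl)oxiran-2-yl]-2-(triethylsilyloxy)ethyl}non-5-en-8-ynoate | C=C(C(=O)OC)[C@@H]([C@@H](O)/C=C(\C)CC#C)C[C@H](O[Si](CC)(CC)CC)[C@]1(C)O[C@H]1CCC(C)=O | intermediate
21 | (4S,5S)-3-methylidene-5-[(1E)-2-methylpent-1-en-4-yn-1-yl]-4-{(2S)-2-[(2R,3S)-2-methyl-3-(3-oxobutyl)oxiran-2-yl]-2-(triethylsilyloxy)ethyl}oxolan-2-one | C=C1C(=O)O[C@@H](/C=C(\C)CC#C)[C@H]1C[C@H](O[Si](CC)(CC)CC)[C@]1(C)O[C@H]1CCC(C)=O | intermediate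
22 | seco-lactone 21 with C6≡C7 converted into the (E)-CH=CH–B(cyclohexyl)2 unit (boron on C7) | C=C1C(=O)O[C@@H](/C=C(\C)C/C=C/B(C2CCCCC2)C2CCCCC2)[C@H]1C[C@H](O[Si](CC)(CC)CC)[C@]1(C)O[C@H]1CCC(C)=O | intermediate
23 | seco-lactone 21 with C6≡C7 converted into the (E)-CH=CH–ZnCH3 unit (zinc on C7) | C=C1C(=O)O[C@@H](/C=C(\C)C/C=C/[Zn]C)[C@H]1C[C@H](O[Si](CC)(CC)CC)[C@]1(C)O[C@H]1CCC(C)=O | intermediate
24 | (1S,2S,3E,6E,8R,11S,12R,13S)-11,12-epoxy-8-hydroxy-13-(triethylsilyloxy)cembra-3,6,15(17)-trien-16,2-olide | C=C1C(=O)O[C@H]2/C=C(\C)C/C=C/[C@](C)(O)CC[C@@H]3O[C@@]3(C)[C@@H](O[Si](CC)(CC)CC)C[C@@H]12 | intermediate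
25 | (1S,2S,3E,6E,8R,11S,12S,13S)-11,12-epoxy-8,13-dihydroxycembra-3,6,15(17)-trien-16,2-olide | C=C1C(=O)O[C@H]2/C=C(\C)C/C=C/[C@](C)(O)CC[C@@H]3O[C@@]3(C)[C@@H](O)C[C@@H]12 | intermediate
26 | (1S,2S,3E,6E,8R,11S,12R,13S)-13-acetoxy-11,12-epoxy-8-hydroxycembra-3,6,15(17)-trien-16,2-olide | C=C1C(=O)O[C@H]2/C=C(\C)C/C=C/[C@](C)(O)CC[C@@H]3O[C@@]3(C)[C@@H](OC(C)=O)C[C@@H]12 | target

**Step count and risks**

Total step count: 17. Longest linear sequence: 12 steps (steps 1 to 8, then 14 to 17).

Most likely to fail, first: step 15. The alkenylzinc may add too slowly to the unactivated ketone at high dilution, leading to protonation or oligomers; methyl transfer may compete; the catalyst may discriminate poorly between the CH3 and CH2 flanks of the ketone; the new C8 alkoxide may open the epoxide under titanium; Cy2BH may partly reduce the methylene lactone or the ketone. The fallback is a Nozaki–Hiyama–Kishi ring closure of an alkenyl iodide, forming the same bond by known chemistry. It sets out from 17 (with 11) and comes back at 24. Alcohol 17 would be treated with Cp2Zr(H)Cl (2.2 equiv, THF) and then I2 to give (2E,5E)-6-iodo-3-methylhexa-2,5-dien-1-ol F1. MnO2 would give (2E,5E)-6-iodo-3-methylhexa-2,5-dienal F2. Coupling of F2 with 11 under the conditions of step 14 (no nickel, so the alkenyl iodide stays untouched) would give the O-trimethylsilyl iodo hydroxy ester F3, then the iodo hydroxy ester F4 after citric acid, then the iodo seco-lactone F5 after PPTS. F5 would be cyclised with CrCl2 (excess) and NiCl2 (catalytic) in DMSO/THF at high dilution to 24. C8 would then form under substrate control, with separation of the 8-epimer if it forms.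

Second: step 14. The remote stereocentres of 11 may erode catalyst control over the aldehyde face; the amine base or Lewis acids may deconjugate the skipped enynal; chloride from Me3SiCl may open the epoxide; lactonisation may stall. The fallback gives up ligand control and uses an indium-mediated Barbier allylation, which is reliably syn. It sets out from 11 and 18 and comes back at 21. Indium powder in THF/water would give hydroxy ester 20 together with methyl (3R,4R,5E)-4-hydroxy-6-methyl-2-methylidene-3-{(2S)-2-[(2R,3S)-2-methyl-3-(3-oxobutyl)oxiran-2-yl]-2-(triethylsilyloxy)ethyl}non-5-en-8-ynoate F6. PPTS would convert these into 21 and the (4R,5R)-configured cis-lactone diastereomer of 21 F7, which would be removed by chromatography.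

Third: step 7. Conversion of the β-silyloxy aldehyde may be slow, with competing β-elimination of triethylsilanol and aldol side reactions of the methyl ketone under prolonged amine catalysis. The fallback is an aldol/selenoxide elimination sequence; it sets out from 7 and comes back at 9. Addition of the lithium enolate of methyl 3-(phenylselanyl)propanoate (LDA, THF, −78 °C) to 7 would give methyl (5S)-3-hydroxy-5-[(2R,3S)-2-methyl-3-(3-oxobutyl)oxiran-2-yl]-2-[(phenylselanyl)methyl]-5-(triethylsilyloxy)pentanoate F8. Oxidation with H2O2/pyridine (CH2Cl2, 0 °C) and syn elimination of the selenoxide would give 9.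

Further compounds
F1 | step 15 | (2E,5E)-6-iodo-3-methylhexa-2,5-dien-1-ol | OC/C=C(\C)C/C=C/I
F2 | step 15 | (2E,5E)-6-iodo-3-methylhexa-2,5-dienal | O=C/C=C(\C)C/C=C/I
F3 | step 15 | methyl (3S,4S,5E,8E)-9-iodo-6-methyl-2-methylidene-3-{(2S)-2-[(2R,3S)-2-methyl-3-(3-oxobutyl)oxiran-2-yl]-2-(triethylsilyloxy)ethyl}-4-(trimethylsilyloxy)nona-5,8-dienoate | C=C(C(=O)OC)[C@@H]([C@@H](O[Si](C)(C)C)/C=C(\C)C/C=C/I)C[C@H](O[Si](CC)(CC)CC)[C@]1(C)O[C@H]1CCC(C)=O
F4 | step 15 | methyl (3S,4S,5E,8E)-4-hydroxy-9-iodo-6-methyl-2-methylidene-3-{(2S)-2-[(2R,3S)-2-methyl-3-(3-oxobutyl)oxiran-2-yl]-2-(triethylsilyloxy)ethyl}nona-5,8-dienoate | C=C(C(=O)OC)[C@@H]([C@@H](O)/C=C(\C)C/C=C/I)C[C@H](O[Si](CC)(CC)CC)[C@]1(C)O[C@H]1CCC(C)=O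
F5 | step 15 | (4S,5S)-5-[(1E,4E)-5-iodo-2-methylpenta-1,4-dien-1-yl]-3-methylidene-4-{(2S)-2-[(2R,3S)-2-methyl-3-(3-oxobutyl)oxiran-2-yl]-2-(triethylsilyloxy)ethyl}oxolan-2-one | C=C1C(=O)O[C@@H](/C=C(\C)C/C=C/I)[C@H]1C[C@H](O[Si](CC)(CC)CC)[C@]1(C)O[C@H]1CCC(C)=O
F6 | step 14 | methyl (3R,4R,5E)-4-hydroxy-6-methyl-2-methylidene-3-{(2S)-2-[(2R,3S)-2-methyl-3-(3-oxobutyl)oxiran-2-yl]-2-(triethylsilyloxy)ethyl}non-5-en-8-ynoate | C=C(C(=O)OC)[C@H]([C@H](O)/C=C(\C)CC#C)C[C@H](O[Si](CC)(CC)CC)[C@]1(C)O[C@H]1CCC(C)=O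
F7 | step 14 | (4R,5R)-3-methylidene-5-[(1E)-2-methylpent-1-en-4-yn-1-yl]-4-{(2S)-2-[(2R,3S)-2-methyl-3-(3-oxobutyl)oxiran-2-yl]-2-(triethylsilyloxy)ethyl}oxolan-2-one | C=C1C(=O)O[C@H](/C=C(\C)CC#C)[C@@H]1C[C@H](O[Si](CC)(CC)CC)[C@]1(C)O[C@H]1CCC(C)=O
F8 | step 7 | methyl (5S)-3-hydroxy-5-[(2R,3S)-2-methyl-3-(3-oxobutyl)oxiran-2-yl]-2-[(phenylselanyl)methyl]-5-(triethylsilyloxy)pentanoate (mixture at C2 and C3) | CC(=O)CC[C@@H]1O[C@@]1(C)[C@@H](O[Si](CC)(CC)CC)CC(O)C(C[Se]c1ccccc1)C(=O)OC
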